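**Strategy**

The flavan is cut at C2–C3. C2 is a benzylic CH bonded to O1, so before ring C exists it is the OCH2 of a ring B benzyl ether on O1 of ring A, activated by both oxygen and aryl toward a rhodium carbene generated at C3 beside the C4 ketone. One enantioselective C–H insertion forges C2–C3, closes ring C as a flavanone and sets C2 as (S). The precursor is a terminal aryl diazoketone whose second ortho oxygen (O5) carries a bulky silyl ether instead of an acetal, so no other O–CH2 sits within reach of the carbene. C4 is then deoxygenated and the C8 prenyl group, which a carbene would cyclopropanate, is added last.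

Key step: step 8

Remark: the enantiomer of Rh2(PTTL)4 is chosen to deliver (2S); the sense of induction on this substrate is checked by analysis of the flavanone.

**Route**

Step 1
Reactants: 1 2,4,6-trihydroxyacetophenone
Product: 2 1-[2,6-dihydroxy-4-(methoxymethoxy)phenyl]ethanone
Conditions: MOMCl (1.0 equiv), iPr2NEt (1.1 equiv), THF, −10 → 0 °C
Reagents that add atoms: chloromethyl methyl ether (MOMCl), COCCl
Why: O-alkylation of a phenol with an α-chloro ether, in which the C4 hydroxyl, the only one not hydrogen-bonded to the ketone and the most acidic, should react first, so that one equivalent of MOMCl should stop at the mono-ether.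

Step 2
Reactants: 3 3-hydroxy-5-methoxybenzaldehyde
Product: 4 3-methoxy-5-(methoxymethoxy)benzaldehyde
Conditions: MOMCl (1.3 equiv), iPr2NEt (1.5 equiv), CH2Cl2, 0 °C → rt
Reagents that add atoms: chloromethyl methyl ether (MOMCl), COCCl
Why: routine MOM protection of a phenol by O-alkylation, needed so that ring B carries no acidic hydrogen in the later base and carbene steps.

Step 3
Reactants: 4 3-methoxy-5-(methoxymethoxy)benzaldehyde
Product: 5 [3-methoxy-5-(methoxymethoxy)phenyl]methanol
Conditions: NaBH4, MeOH, 0 °C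
Reagents that add atoms: none
Why: borohydride reduction of an aldehyde to the primary alcohol, to which the methyl and MOM ethers are inert.

Step 4
Reactants: 5 [3-methoxy-5-(methoxymethoxy)phenyl]methanol
Product: 6 1-(bromomethyl)-3-methoxy-5-(methoxymethoxy)benzene
Conditions: CBr4, PPh3, CH2Cl2, 0 °C
Reagents that add atoms: carbon tetrabromide, BrC(Br)(Br)Br
Why: Appel bromination of a benzylic alcohol under neutral conditions, chosen so that the acid-labile MOM acetal survives.

Step 5
Reactants: 2 1-[2,6-dihydroxy-4-(methoxymethoxy)phenyl]ethanone; 6 1-(bromomethyl)-3-methoxy-5-(methoxymethoxy)benzene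
Product: 7 1-[2-hydroxy-6-[[3-methoxy-5-(methoxymethoxy)phenyl]methoxy]-4-(methoxymethoxy)phenyl]ethanone
Conditions: 6 (1.0 equiv), K2CO3 (1.2 equiv), acetone, 50 °C
Reagents that add atoms: none
Why: Williamson etherification of one of two equivalent phenols, which should stop at the mono-ether because the remaining hydroxyl is then locked in a hydrogen bond to the ketone and is far less nucleophilic.

Step 6
Reactants: 7 1-[2-hydroxy-6-[[3-methoxy-5-(methoxymethoxy)phenyl]methoxy]-4-(methoxymethoxy)phenyl]ethanone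
Product: 8 1-[2-[[3-methoxy-5-(methoxymethoxy)phenyl]methoxy]-4-(methoxymethoxy)-6-[tri(propan-2-yl)silyloxy]phenyl]ethanone
Conditions: TIPSCl (1.3 equiv), imidazole (2.5 equiv), DMAP (cat.), DMF, 40 °C
Reagents that add atoms: chlorotri(propan-2-yl)silane (TIPSCl), CC(C)[Si](Cl)(C(C)C)C(C)C
Why: imidazole-promoted silylation of the last phenol, which places on the future O5 a group without an oxygen-activated C–H bond and with a shielded, weakly basic oxygen.

Step 7
Reactants: 8 1-[2-[[3-methoxy-5-(methoxymethoxy)phenyl]methoxy]-4-(methoxymethoxy)-6-[tri(propan-2-yl)silyloxy]phenyl]ethanone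
Product: 10 2-diazo-1-[2-[[3-methoxy-5-(methoxymethoxy)phenyl]methoxy]-4-(methoxymethoxy)-6-[tri(propan-2-yl)silyloxy]phenyl]ethanone, via trifluoroacetyl ketone 9 (not isolated)
Conditions: LiHMDS (1.1 equiv), THF, −78 °C; CF3CO2CH2CF3 (1.2 equiv), −78 °C; aq. NH4Cl work-up; then 4-acetamidobenzenesulfonyl azide (1.5 equiv), Et3N (1.5 equiv), H2O (1 equiv), MeCN, rt
Reagents that add atoms: 4-acetamidobenzenesulfonyl azide, CC(=O)Nc1ccc(cc1)S(=O)(=O)N=[N+]=[N-]
Why: Danheiser detrifluoroacetylative diazo transfer, in which Claisen trifluoroacetylation of the only possible enolate activates the methyl carbon for Regitz diazo transfer and the trifluoroacetyl group then leaves on the sulfonamide nitrogen, all at temperatures where the hindered TIPS ether should not migrate.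

Step 8
Reactants: 10 2-diazo-1-[2-[[3-methoxy-5-(methoxymethoxy)phenyl]methoxy]-4-(methoxymethoxy)-6-[tri(propan-2-yl)silyloxy]phenyl]ethanone
Product: 11 (2S)-2-[3-methoxy-5-(methoxymethoxy)phenyl]-7-(methoxymethoxy)-5-[tri(propan-2-yl)silyloxy]-2,3-dihydrochromen-4-one
Conditions: Rh2(PTTL)4 [dirhodium tetrakis(N-phthaloyl-tert-leucinate)] (1 mol %; whichever enantiomer delivers the (2S)-flavanone), CH2Cl2, 0 °C, slow addition of 10
Reagents that add atoms: none
Why: Rh2(PTTL)4 expels N2 from 10 and the resulting electrophilic carbenoid at C3 takes up one hydrogen of the O1–CH2–aryl group through a concerted three-centre, hydride-transfer-like transition state, which creates the C2–C3 bond. The closest known reaction type is the intramolecular C–H insertion of ortho-alkoxyaryl α-diazoketones to 2-substituted chroman-4-ones under chiral carboxylate dimers of divalent rhodium. Ring C closes in a 1,6 sense through a six-membered array (C3, C4, C4a, C8a, O1, C2) in which the ring B aryl group can lie pseudo-equatorial. C2 is set under catalyst control: the phthalimido walls of the four tert-leucinate ligands expose one of the two enantiotopic benzylic hydrogens to the carbenoid, with the catalyst enantiomer chosen to give (S). The step needs insertion to win over attack of O1 on the carbenoid (oxonium ylide, then 1,2-benzyl shift), which is helped by O1 being a weakly basic vinylogous ester oxygen, by the C–H bond being activated by both oxygen and ring B, and by the use of a rhodium carboxylate. On the other flank the O5 TIPS ether has no oxygen-activated C–H within six-membered reach and its bulk turns the carbenoid toward O1, while the MOM groups on O7 and ring B are too far away to interfere.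

Step 9
Reactants: 11 (2S)-2-[3-methoxy-5-(methoxymethoxy)phenyl]-7-(methoxymethoxy)-5-[tri(propan-2-yl)silyloxy]-2,3-dihydrochromen-4-one
Product: 12 (2S,4S)-2-[3-methoxy-5-(methoxymethoxy)phenyl]-7-(methoxymethoxy)-5-[tri(propan-2-yl)silyloxy]-3,4-dihydro-2H-chromen-4-ol
Conditions: NaBH4, MeOH/THF (1:1), 0 °C
Reagents that add atoms: none
Why: borohydride reduction of the aryl ketone under substrate control (axial hydride delivery should favour the 2,4-cis alcohol), run cold to avoid base-induced ring opening at C2; the C4 centre is erased in step 10, so any trans epimer is carried along.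

Step 10
Reactants: 12 (2S,4S)-2-[3-methoxy-5-(methoxymethoxy)phenyl]-7-(methoxymethoxy)-5-[tri(propan-2-yl)silyloxy]-3,4-dihydro-2H-chromen-4-ol
Product: 13 (2S)-2-[3-methoxy-5-(methoxymethoxy)phenyl]-7-(methoxymethoxy)-5-[tri(propan-2-yl)silyloxy]-3,4-dihydro-2H-chromene
Conditions: Et3SiH (5 equiv), TFA (2 equiv), CH2Cl2, −40 → −20 °C
Reagents that add atoms: none
Why: ionic hydrogenation, in which the C4 hydroxyl ionises under very mild acid to a benzylic cation stabilised by O1, O5 and O7 and is trapped by silane hydride, conditions under which the MOM and TIPS ethers and C2 should be untouched.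

Step 11
Reactants: 13 (2S)-2-[3-methoxy-5-(methoxymethoxy)phenyl]-7-(methoxymethoxy)-5-[tri(propan-2-yl)silyloxy]-3,4-dihydro-2H-chromene
Product: 14 (2S)-8-bromo-2-[3-methoxy-5-(methoxymethoxy)phenyl]-7-(methoxymethoxy)-5-[tri(propan-2-yl)silyloxy]-3,4-dihydro-2H-chromene
Conditions: NBS (1.0 equiv), CH2Cl2, −78 → −40 °C, dark
Reagents that add atoms: N-bromosuccinimide, O=C1CCC(=O)N1Br
Why: electrophilic aromatic bromination, expected on ring A (three oxygen donors against two on ring B) and at C8, the usual site in 5,7-di-O-protected flavans, with C6 further shielded between the TIPS and MOM ethers.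

Step 12
Reactants: 14 (2S)-8-bromo-2-[3-methoxy-5-(methoxymethoxy)phenyl]-7-(methoxymethoxy)-5-[tri(propan-2-yl)silyloxy]-3,4-dihydro-2H-chromene; 15 prenyl bromide (1-bromo-3-methylbut-2-ene)
Product: 18 (2S)-2-[3-methoxy-5-(methoxymethoxy)phenyl]-7-(methoxymethoxy)-8-(3-methylbut-2-enyl)-5-[tri(propan-2-yl)silyloxy]-3,4-dihydro-2H-chromene, via C8 aryllithium 16 (not isolated), via C8 arylcopper 17 (not isolated)
Conditions: t-BuLi (2.1 equiv), THF, −78 °C; CuBr·SMe2 (1.1 equiv), −78 → −40 °C; 15 (1.5 equiv), −78 → 0 °C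
Reagents that add atoms: none
Why: bromine–lithium exchange (faster than any deprotonation at −78 °C and stabilised by the neighbouring MOM ether), transmetalation to copper and SN2 allylation at the primary carbon of prenyl bromide, with the TIPS group meta to the metal and so unable to migrate.

Step 13
Reactants: 18 (2S)-2-[3-methoxy-5-(methoxymethoxy)phenyl]-7-(methoxymethoxy)-8-(3-methylbut-2-enyl)-5-[tri(propan-2-yl)silyloxy]-3,4-dihydro-2H-chromene
Product: 20 (2S)-2-(3-hydroxy-5-methoxyphenyl)-8-(3-methylbut-2-enyl)-3,4-dihydro-2H-chromene-5,7-diol, via C5 phenol 19 (not isolated)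
Conditions: TBAF (1.1 equiv), THF, 0 °C; then MeOH, aq. HCl (3 M), 40 °C, stopped as soon as the MOM groups are gone
Reagents that add atoms: none
Why: fluoride desilylation followed in the same flask by acid-catalysed acetal exchange of the two MOM ethers with methanol, under conditions mild enough that the ring B methyl ether, the C2 ether (no cation-stabilising para donor on ring B) and the prenyl double bond should survive.

**Compound list**

1 | 2,4,6-trihydroxyacetophenone | CC(=O)c1c(O)cc(O)cc1O | starting material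
2 | 1-[2,6-dihydroxy-4-(methoxymethoxy)phenyl]ethanone | CC(=O)c1c(O)cc(OCOC)cc1O | intermediate
3 | 3-hydroxy-5-methoxybenzaldehyde | COc1cc(O)cc(C=O)c1 | starting material
4 | 3-methoxy-5-(methoxymethoxy)benzaldehyde | COCOc1cc(OC)cc(C=O)c1 | intermediate
5 | [3-methoxy-5-(methoxymethoxy)phenyl]methanol | COCOc1cc(OC)cc(CO)c1 | intermediate
6 | 1-(bromomethyl)-3-methoxy-5-(methoxymethoxy)benzene | COCOc1cc(OC)cc(CBr)c1 | intermediate
7 | 1-[2-hydroxy-6-[[3-methoxy-5-(methoxymethoxy)phenyl]methoxy]-4-(methoxymethoxy)phenyl]ethanone | CC(=O)c1c(O)cc(OCOC)cc1OCc1cc(OC)cc(OCOC)c1 | intermediate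
8 | 1-[2-[[3-methoxy-5-(methoxymethoxy)phenyl]methoxy]-4-(methoxymethoxy)-6-[tri(propan-2-yl)silyloxy]phenyl]ethanone | CC(=O)c1c(O[Si](C(C)C)(C(C)C)C(C)C)cc(OCOC)cc1OCc1cc(OC)cc(OCOC)c1 | intermediate
9 | 4,4,4-trifluoro-1-[2-[[3-methoxy-5-(methoxymethoxy)phenyl]methoxy]-4-(methoxymethoxy)-6-[tri(propan-2-yl)silyloxy]phenyl]butane-1,3-dione (not isolated) | O=C(CC(=O)C(F)(F)F)c1c(O[Si](C(C)C)(C(C)C)C(C)C)cc(OCOC)cc1OCc1cc(OC)cc(OCOC)c1 | intermediate
10 | 2-diazo-1-[2-[[3-methoxy-5-(methoxymethoxy)phenyl]methoxy]-4-(methoxymethoxy)-6-[tri(propan-2-yl)silyloxy]phenyl]ethanone | COCOc1cc(OC)cc(COc2cc(OCOC)cc(O[Si](C(C)C)(C(C)C)C(C)C)c2C(=O)C=[N+]=[N-])c1 | intermediate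
11 | (2S)-2-[3-methoxy-5-(methoxymethoxy)phenyl]-7-(methoxymethoxy)-5-[tri(propan-2-yl)silyloxy]-2,3-dihydrochromen-4-one | COCOc1cc(OC)cc([C@@H]2CC(=O)c3c(O[Si](C(C)C)(C(C)C)C(C)C)cc(OCOC)cc3O2)c1 | intermediate
12 | (2S,4S)-2-[3-methoxy-5-(methoxymethoxy)phenyl]-7-(methoxymethoxy)-5-[tri(propan-2-yl)silyloxy]-3,4-dihydro-2H-chromen-4-ol (drawn as the expected major 2,4-cis epimer) | COCOc1cc(OC)cc([C@@H]2C[C@H](O)c3c(O[Si](C(C)C)(C(C)C)C(C)C)cc(OCOC)cc3O2)c1 | intermediate
13 | (2S)-2-[3-methoxy-5-(methoxymethoxy)phenyl]-7-(methoxymethoxy)-5-[tri(propan-2-yl)silyloxy]-3,4-dihydro-2H-chromene | COCOc1cc(OC)cc([C@@H]2CCc3c(O[Si](C(C)C)(C(C)C)C(C)C)cc(OCOC)cc3O2)c1 | intermediate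
14 | (2S)-8-bromo-2-[3-methoxy-5-(methoxymethoxy)phenyl]-7-(methoxymethoxy)-5-[tri(propan-2-yl)silyloxy]-3,4-dihydro-2H-chromene | COCOc1cc(OC)cc([C@@H]2CCc3c(O[Si](C(C)C)(C(C)C)C(C)C)cc(OCOC)c(Br)c3O2)c1 | intermediate
15 | prenyl bromide (1-bromo-3-methylbut-2-ene) | CC(C)=CCBr | starting material
16 | [(2S)-2-[3-methoxy-5-(methoxymethoxy)phenyl]-7-(methoxymethoxy)-5-[tri(propan-2-yl)silyloxy]-3,4-dihydro-2H-chromen-8-yl]lithium (not isolated) | COCOc1cc(OC)cc([C@@H]2CCc3c(O[Si](C(C)C)(C(C)C)C(C)C)cc(OCOC)c([Li])c3O2)c1 | intermediate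
17 | [(2S)-2-[3-methoxy-5-(methoxymethoxy)phenyl]-7-(methoxymethoxy)-5-[tri(propan-2-yl)silyloxy]-3,4-dihydro-2H-chromen-8-yl]copper (not isolated) | COCOc1cc(OC)cc([C@@H]2CCc3c(O[Si](C(C)C)(C(C)C)C(C)C)cc(OCOC)c([Cu])c3O2)c1 | intermediate
18 | (2S)-2-[3-methoxy-5-(methoxymethoxy)phenyl]-7-(methoxymethoxy)-8-(3-methylbut-2-enyl)-5-[tri(propan-2-yl)silyloxy]-3,4-dihydro-2H-chromene | COCOc1cc(OC)cc([C@@H]2CCc3c(O[Si](C(C)C)(C(C)C)C(C)C)cc(OCOC)c(CC=C(C)C)c3O2)c1 | intermediate
19 | (2S)-2-[3-methoxy-5-(methoxymethoxy)phenyl]-7-(methoxymethoxy)-8-(3-methylbut-2-enyl)-3,4-dihydro-2H-chromen-5-ol (not isolated) | COCOc1cc(OC)cc([C@@H]2CCc3c(O)cc(OCOC)c(CC=C(C)C)c3O2)c1 | intermediate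
20 | (2S)-2-(3-hydroxy-5-methoxyphenyl)-8-(3-methylbut-2-enyl)-3,4-dihydro-2H-chromene-5,7-diol | COc1cc(O)cc([C@@H]2CCc3c(O)cc(O)c(CC=C(C)C)c3O2)c1 | target

**Step count and risks**

Total step count: 13. Longest linear sequence: 12 steps (steps 2 to 13, from 3-hydroxy-5-methoxybenzaldehyde).

Steps most likely to fail:

1. Step 8. The carbenoid may be captured by the O1 lone pair, giving an oxonium ylide that undergoes a 1,2-benzyl shift instead of insertion, or the chiral pocket may distinguish the two enantiotopic benzylic hydrogens poorly. The fallback builds ring C by oxa-Michael closure and resolves afterwards; it sets out from 2 and 4 and comes back at 11. Claisen–Schmidt condensation of 2 with 4 (KOH, EtOH/H2O, rt) should give the chalcone (E)-1-[2,6-dihydroxy-4-(methoxymethoxy)phenyl]-3-[3-methoxy-5-(methoxymethoxy)phenyl]prop-2-en-1-one F1. Closure of this 2′,6′-dihydroxychalcone (NaOAc, EtOH, reflux) should give the racemic 5-hydroxyflavanone F2, and silylation (TIPSCl, imidazole, DMF) the racemic silyl ether F3. Kinetic resolution by asymmetric transfer hydrogenation (RuCl(p-cymene)[(R,R)-TsDPEN] or its (S,S) antipode, whichever consumes the (2R)-ketone faster; HCO2H/Et3N, EtOAc, rt) should convert the (2R)-enantiomer into the cis-alcohol (2R,4R)-flavan-4-ol F4, which is separated by chromatography. The unreacted (2S)-ketone is 11.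

2. Step 11. Bromine may enter at C6 or on ring B in competition with C8, or a second bromination may follow. The fallback delivers the prenyl group to C8 by sigmatropic shifts instead of electrophilic substitution; it sets out from 11 and comes back at 19. Buffered desilylation (TBAF, AcOH, THF, 0 °C) should give the (2S)-5-hydroxyflavanone F5, and Mitsunobu etherification with 3-methylbut-2-en-1-ol (PPh3, DIAD, THF, 0 °C) its 5-O-prenyl ether F6. Eu(fod)3 (10 mol %) in CHCl3 at 60 °C should then trigger a Claisen shift to C6 followed by a Cope shift to C8, giving the (2S)-5-hydroxy-8-prenylflavanone F7. Ethyl chloroformate and Et3N (THF, 0 °C) convert the chelated phenol into the ethyl carbonate F8, which NaBH4 in aqueous THF should reduce through the ortho-quinone methide to 19. Compound 19 then enters the acid stage of step 13.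

3. Step 12. The arylcopper may attack the tertiary end of the allyl system (SN2′, giving the 1,1-dimethylallyl isomer), or the aryllithium may be lost by proton transfer before coupling. The fallback replaces the organolithium and copper chemistry by palladium catalysis and olefin metathesis; it sets out from 14 and comes back at 18. Stille coupling with allyltributylstannane (Pd(P(t-Bu)3)2, dioxane, 90 °C) should give the (2S)-8-allylflavan F9, for which no regiochemical question arises. Cross-metathesis with excess 2-methylbut-2-ene (second-generation Grubbs catalyst RuCl2(=CHPh)(PCy3)(H2IMes), CH2Cl2, 40 °C) should then give 18.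

**Further compounds**

F1 | step 8 | (E)-1-[2,6-dihydroxy-4-(methoxymethoxy)phenyl]-3-[3-methoxy-5-(methoxymethoxy)phenyl]prop-2-en-1-one | COCOc1cc(OC)cc(/C=C/C(=O)c2c(O)cc(OCOC)cc2O)c1
F2 | step 8 | racemic 5-hydroxy-2-[3-methoxy-5-(methoxymethoxy)phenyl]-7-(methoxymethoxy)-2,3-dihydrochromen-4-one | COCOc1cc(OC)cc(C2CC(=O)c3c(O)cc(OCOC)cc3O2)c1
F3 | step 8 | racemic 2-[3-methoxy-5-(methoxymethoxy)phenyl]-7-(methoxymethoxy)-5-[tri(propan-2-yl)silyloxy]-2,3-dihydrochromen-4-one | COCOc1cc(OC)cc(C2CC(=O)c3c(O[Si](C(C)C)(C(C)C)C(C)C)cc(OCOC)cc3O2)c1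
F4 | step 8 | (2R,4R)-2-[3-methoxy-5-(methoxymethoxy)phenyl]-7-(methoxymethoxy)-5-[tri(propan-2-yl)silyloxy]-3,4-dihydro-2H-chromen-4-ol | COCOc1cc(OC)cc([C@H]2C[C@@H](O)c3c(O[Si](C(C)C)(C(C)C)C(C)C)cc(OCOC)cc3O2)c1
F5 | step 11 | (2S)-5-hydroxy-2-[3-methoxy-5-(methoxymethoxy)phenyl]-7-(methoxymethoxy)-2,3-dihydrochromen-4-one | COCOc1cc(OC)cc([C@@H]2CC(=O)c3c(O)cc(OCOC)cc3O2)c1
F6 | step 11 | (2S)-2-[3-methoxy-5-(methoxymethoxy)phenyl]-7-(methoxymethoxy)-5-(3-methylbut-2-enoxy)-2,3-dihydrochromen-4-one | COCOc1cc(OC)cc([C@@H]2CC(=O)c3c(OCC=C(C)C)cc(OCOC)cc3O2)c1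
F7 | step 11 | (2S)-5-hydroxy-2-[3-methoxy-5-(methoxymethoxy)phenyl]-7-(methoxymethoxy)-8-(3-methylbut-2-enyl)-2,3-dihydrochromen-4-one | COCOc1cc(OC)cc([C@@H]2CC(=O)c3c(O)cc(OCOC)c(CC=C(C)C)c3O2)c1
F8 | step 11 | ethyl [(2S)-2-[3-methoxy-5-(methoxymethoxy)phenyl]-7-(methoxymethoxy)-8-(3-methylbut-2-enyl)-4-oxo-2,3-dihydrochromen-5-yl] carbonate | COCOc1cc(OC)cc([C@@H]2CC(=O)c3c(OC(=O)OCC)cc(OCOC)c(CC=C(C)C)c3O2)c1
F9 | step 12 | (2S)-2-[3-methoxy-5-(methoxymethoxy)phenyl]-7-(methoxymethoxy)-8-(prop-2-enyl)-5-[tri(propan-2-yl)silyloxy]-3,4-dihydro-2H-chromene | COCOc1cc(OC)cc([C@@H]2CCc3c(O[Si](C(C)C)(C(C)C)C(C)C)cc(OCOC)c(CC=C)c3O2)c1
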